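# Proposed total synthesis of ferocaulidin by carbene-catalysed desymmetrization of a cyclohexadienone

Drimane numbering is used for all bicyclic compounds: ring A = C1–C5 and C10; ring B = C5–C10; C11 on C9; C12 on C8; C13 and C14 on C4; C15 on C10. "Nor" marks methyl carbons that are not yet present.

## Analysis of the target

Ferocaulidin is a drimane sesquiterpene ether of umbelliferone. Its core is a trans-fused decalin: ring A carries the C3 hydroxyl and the C4 gem-dimethyl group, and ring B is a 7-en-6-one with the C12 methyl on C8 and the aryloxymethyl carbon C11 on C9. The four stereocentres are C3, C5, C9 and C10 (3S,5S,9R,10S). H-5 is trans to the C10 methyl, C11 is cis to the C10 methyl (equatorial on ring B), and the hydroxyl is trans to the C10 methyl, hence axial and next to the gem-dimethyl group. The sensitive parts are the enone (its γ-hydrogen at C9 and α'-hydrogen at C5 make both neighbouring centres base-labile), the coumarin lactone and the hindered axial carbinol. The difficulty lies around the quaternary C10, which is bracketed by C9, C5 and a fully substituted C4, and in placing oxygen at both C3 and C6. The strategy rests on one structural fact: the C3 and C6 oxygens are 1,4-related through C4–C5, and C10 is para to C3 in ring A. Ring A can therefore be a prochiral 4-alkyl-4-methylcyclohexa-2,5-dienone whose β-carbon is C5, and the C6 carbonyl an aldehyde that adds to it with inverted polarity, forming C5–C6, ring B and the 1,4-dicarbonyl pattern in one step.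

## Retrosynthetic reasoning

**C11–O aryl bond (33 ⇒ 31 + 32).** The ether is cut last, so the coumarin lactone never meets enolate, hydride or cuprate chemistry. Forward, a primary alcohol must be etherified with the phenol 32 in the presence of an unprotected but very hindered secondary alcohol.

**C8–C12 and the C7=C8 unsaturation (31 ⇒ 30 ⇒ 28 ⇒ 26).** The methyl on C8 and the enone are taken back to the saturated trans-fused 6-ketone 26. Forward this is two dehydrogenations flanking a conjugate methyl addition to 28. It is placed after the ring fusion is correct, so the finished enone, whose C9 centre is γ-acidic and may not be the thermodynamic epimer, never sees equilibrating base.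

**C5 configuration (26 ⇒ 25 ⇒ 24).** The key step can only deliver a cis ring fusion, so C5 is corrected by equilibration through the C6 ketone. This is done only after the gem-dimethyl group is in place, because that group is what makes the trans isomer strongly preferred.

**C3–H bond (24 ⇒ 23 ⇒ 22).** The carbinol is taken back to the C3 ketone while C6 is still a ketal. At that stage only one carbonyl is present, and the cis-fused skeleton offers a clear convex face for hydride.

**C1=C2 and the two C4–CH3 bonds (22 ⇒ 21 ⇒ 19 ⇒ 18).** The gem-dimethyl group is cut back to the C4 methylene of enone 19. The C1=C2 double bond is kept until then because it leaves C4 as the only enolisable carbon once C6 is masked. The ketal in 19 serves to tell the two carbonyls of 18 apart.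

**C5–C6 bond (18 ⇒ 17), the key disconnection.** Cutting C5–C6 opens ring B and turns the 1,4-diketone into aldehyde 17 tethered to a symmetric dienone. Nowhere else does one cut remove a ring, two stereocentres (C5, C10) and the C6 oxidation state together. Forward, a chiral carbene must choose one of the two diastereotopic enone arms. Ring fusion is cis by geometry. In the chair-like closure onto the required arm the CH2OSi group on C9 is axial, so the C9 centre does not help and the carbene has to make the choice.

**Functional-group adjustments (17 ⇒ 16 ⇒ 15 ⇒ 13).** The aldehyde comes from a primary TBS ether, and the dienone from cyclohexenone 13 by dehydrogenation. Dehydrogenation also erases the uncontrolled C10 centre of 13.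

**Ring A (13 ⇒ 10 + 11).** The cyclohexenone is cut at C10–C1 and C4=C5 into the α-branched aldehyde 10 and the four-carbon unit 11 (annulation). The quaternary carbon is formed here without any need for stereocontrol.

**C9–C10 bond and the C9 centre (10 ⇒ 8 ⇒ 7 ⇒ 2 + 5).** The only stereocentre of the precursor is set by an amine-catalysed conjugate addition of aldehyde 2 to nitroalkene 5. The nitro-bearing carbon becomes the aldehyde carbon of 10, and the aldehyde carbon of 2 becomes C11.

**Starting materials (2 ⇐ 1; 5 ⇐ 3).** One oxidation and one dehydration.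

## Alternatives that were turned down

**Alternative 1: ring-contracting Ireland–Claisen rearrangement.**
- Disconnection: C9–C10, traced back to a C6–O bond.
- Forward key step: the silyl ketene acetal of δ-lactone A1 (C11 as acyl carbon, ring oxygen on allylic C6, ring A with a C5=C10 double bond) would rearrange to the Δ5-octalin acid A2 with quaternary C10.
- For: chirality at C6 is relayed to C10 intramolecularly; C12 and the C3 oxygen are already present; the C5=C6 alkene is a handle for the C6 oxygen.
- Against: the lactone forces a boat transition state, and in it the carboxyl emerges trans to the C10 methyl (see C9 in A2), so C9 must be epimerized afterwards. A tetrasubstituted alkene terminus has to be attacked. A1 needs three stereocentres (C3, C6, C8) built beforehand. The C6 oxygen is lost in the rearrangement and must be put back, and C11 must be reduced.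
- Comparison: on the certainty of the C10 configuration it is stronger than the chosen route, because the transfer cannot be mismatched. The chosen route offers a much shorter precursor with one stereocentre, delivers C6 already oxidized, and avoids removing and restoring oxygen at C6.

**Alternative 2: siloxydiene Diels–Alder reaction.**
- Disconnection: C7–C8 and C9–C10 together.
- Forward key step: thermal cycloaddition of the 2-silyloxydiene A3 (C7=C6(OSi)–C5=C10 on ring A) with methyl but-2-ynoate A4 to the 1,4-cyclohexadiene A5.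
- For: the most convergent plan; ring B arrives with C12, C11 (as ester) and the C6 oxygen (as enol ether), with the electronically favoured regiochemistry.
- Against: the diene terminus C10 is fully substituted, and the diene must become planar against the C4 gem-dimethyl group, so reactivity toward an unactivated ynoate should be low. The only element that can choose the face at C10 is the remote C3 silyloxy group, and the target needs bond formation on the face that carries it. C5 and C9 would both be created later by protonation, and the equatorial C9 arrangement is not thermodynamically secure.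
- Comparison: on step count it is clearly stronger. The chosen strategy gives a defined handle for each centre: C9 by asymmetric catalysis, C10 by the carbene, C5 by equilibration, C3 by convex-face reduction.

**Alternative 3: Robinson annulation onto a ring B ketone.**
- Disconnection: C1–C10 and C4–C5.
- Forward key step: the more substituted enolate of ketone A6 adds to 11 and aldol condensation closes ring A as the Δ4-3-one A7.
- For: classical and scalable; the enolate reacts anti to the C9 substituent, so the C10 methyl ends cis to C11 under matched substrate control; the C8 methyl centre, later erased by C7=C8, fixes the conformation; the enone allows gem-dimethylation at C4.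
- Against: A6 must be made as a single enantiomer with two controlled centres. C6 carries no oxygen, so it has to be introduced later through the C5=C6 alkene, with C5 set at that stage. Annulation at a fully substituted α-carbon next to a branched centre is sluggish.
- Comparison: in reliability of the ring construction and in matched control of C10 it is at least as strong. The chosen strategy offers ring B and the C6 oxygen in one step from an acyclic precursor with a single catalytically set centre, at the price of a less certain key step.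

Key step: step 10

## Route

Remarks on the chemistry (assumptions):
- Compounds 1 and 3 are taken as commercial.
- The (5aS,10bR) antipode of the triazolium salt is assumed to be the one whose carbene attacks the required arm; if the sense is the reverse, the (5aR,10bS) antipode is used with nothing else changed.
- Compounds 10, 12, 13 and 14 are carried as epimer mixtures at the future C10, and 20 and 29 at C4 and C8; these centres are erased later.

Step 1
Reactants: 1 5-[(tert-butyldimethylsilyl)oxy]pentan-1-ol
Product: 2 5-[(tert-butyldimethylsilyl)oxy]pentanal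
Conditions: TEMPO (10 mol %), PhI(OAc)2 (1.1 equiv), CH2Cl2, 23 °C
Reagents that add atoms: none
Why: Oxoammonium (TEMPO) oxidation of a primary alcohol stops at the aldehyde and leaves the silyl ether untouched.

Step 2
Reactants: 3 1-nitropropan-2-ol
Product: 5 (E)-1-nitroprop-1-ene, via mesylate 4 (not isolated)
Conditions: MsCl, Et3N (2.2 equiv), CH2Cl2, −10 → 0 °C
Reagents that add atoms: none
Why: Mesylation and E1cB elimination (dehydration of a nitroaldol) give the conjugated (E)-nitroalkene, which is volatile and is used as a solution.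

Step 3
Reactants: 2 5-[(tert-butyldimethylsilyl)oxy]pentanal; 5 (E)-1-nitroprop-1-ene
Product: 7 (2R,3R)-2-{3-[(tert-butyldimethylsilyl)oxy]propyl}-3-methyl-4-nitrobutan-1-ol, via nitro aldehyde 6 (not isolated)
Conditions: (S)-2-[diphenyl(trimethylsilyloxy)methyl]pyrrolidine (10 mol %), 4-nitrophenol (10 mol %), toluene, 0 → 23 °C; then NaBH4, MeOH, 0 °C
Reagents that add atoms: none
Why: Enamine-catalysed Michael addition of an aldehyde to a nitroalkene: the (S)-diarylprolinol silyl ether shields one face of the (E)-enamine, so the aldehyde α-carbon (future C9) is formed R, with the adjacent methyl centre (later erased) set alongside. Immediate NaBH4 reduction prevents α-epimerization.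

Step 4
Reactants: 7 (2R,3R)-2-{3-[(tert-butyldimethylsilyl)oxy]propyl}-3-methyl-4-nitrobutan-1-ol
Product: 8 tert-butyl{[(2R,3R)-2-{3-[(tert-butyldimethylsilyl)oxy]propyl}-3-methyl-4-nitrobutyl]oxy}diphenylsilane
Conditions: TBDPSCl, imidazole, DMF, 23 °C
Reagents that add atoms: tert-butyl(chloro)diphenylsilane, CC(C)(C)[Si](Cl)(c1ccccc1)c2ccccc2
Why: Standard silylation of a primary alcohol; the TBDPS ether on C11–O survives the later acid and base steps and is orthogonal to the primary TBS ether.

Step 5
Reactants: 8 tert-butyl{[(2R,3R)-2-{3-[(tert-butyldimethylsilyl)oxy]propyl}-3-methyl-4-nitrobutyl]oxy}diphenylsilane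
Product: 10 (3R)-6-[(tert-butyldimethylsilyl)oxy]-3-{[(tert-butyldiphenylsilyl)oxy]methyl}-2-methylhexanal (C2 epimers), via sodium nitronate 9 (not isolated)
Conditions: NaOMe (1.1 equiv), MeOH, 0 °C; then O3, MeOH/CH2Cl2, −78 °C; N2 purge
Reagents that add atoms: ozone, [O-][O+]=O
Why: Oxidative Nef reaction: ozone cleaves the nitronate C=N bond at −78 °C under non-acidic conditions that both silyl ethers tolerate. Epimerization next to the new aldehyde does not matter, because that carbon becomes the quaternary C10.

Step 6
Reactants: 10 (3R)-6-[(tert-butyldimethylsilyl)oxy]-3-{[(tert-butyldiphenylsilyl)oxy]methyl}-2-methylhexanal; 11 methyl vinyl ketone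
Product: 13 4-{(2R)-5-[(tert-butyldimethylsilyl)oxy]-1-[(tert-butyldiphenylsilyl)oxy]pentan-2-yl}-4-methylcyclohex-2-en-1-one (C4 epimers), via keto aldehyde 12 (not isolated)
Conditions: pyrrolidine (30 mol %), AcOH (30 mol %), toluene, 23 → 80 °C
Reagents that add atoms: none
Why: Robinson annulation through the enamine: Michael addition of the α-branched aldehyde to 11 creates the quaternary carbon (future C10), and amine/acid-catalysed aldol condensation closes the 4,4-disubstituted cyclohexenone. The new centre is left uncontrolled because the next step removes it.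

Step 7
Reactants: 13 4-{(2R)-5-[(tert-butyldimethylsilyl)oxy]-1-[(tert-butyldiphenylsilyl)oxy]pentan-2-yl}-4-methylcyclohex-2-en-1-one
Product: 15 4-{(2R)-5-[(tert-butyldimethylsilyl)oxy]-1-[(tert-butyldiphenylsilyl)oxy]pentan-2-yl}-4-methylcyclohexa-2,5-dien-1-one, via silyl dienol ether 14 (not isolated)
Conditions: LiN(SiMe3)2, Me3SiCl, THF, −78 °C; then Pd(OAc)2 (1.1 equiv), MeCN, 23 °C
Reagents that add atoms: none
Why: Saegusa–Ito dehydrogenation: kinetic α'-enolization gives the 2-silyloxydiene, and the enolate of divalent palladium undergoes β-hydride elimination to the cross-conjugated dienone, in which C10 is no longer stereogenic.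

Step 8
Reactants: 15 4-{(2R)-5-[(tert-butyldimethylsilyl)oxy]-1-[(tert-butyldiphenylsilyl)oxy]pentan-2-yl}-4-methylcyclohexa-2,5-dien-1-one
Product: 16 4-{(2R)-1-[(tert-butyldiphenylsilyl)oxy]-5-hydroxypentan-2-yl}-4-methylcyclohexa-2,5-dien-1-one
Conditions: pyridinium p-toluenesulfonate (20 mol %), MeOH, 23 °C
Reagents that add atoms: none
Why: Mild acid-catalysed methanolysis removes the primary TBS ether much faster than the bulkier, more acid-stable TBDPS ether; the dienone is inert to this weak acid.

Step 9
Reactants: 16 4-{(2R)-1-[(tert-butyldiphenylsilyl)oxy]-5-hydroxypentan-2-yl}-4-methylcyclohexa-2,5-dien-1-one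
Product: 17 (4R)-5-[(tert-butyldiphenylsilyl)oxy]-4-(1-methyl-4-oxocyclohexa-2,5-dien-1-yl)pentanal
Conditions: Dess–Martin periodinane, CH2Cl2, 0 → 23 °C
Reagents that add atoms: none
Why: Dess–Martin oxidation of a primary alcohol under near-neutral conditions gives the aldehyde without touching the dienone or the silyl ether.

Step 10
Reactants: 17 (4R)-5-[(tert-butyldiphenylsilyl)oxy]-4-(1-methyl-4-oxocyclohexa-2,5-dien-1-yl)pentanal
Product: 18 (5S,9R,10S)-11-(tert-butyldiphenylsilyloxy)-12,13,14-trinordrim-1-ene-3,6-dione (cis-fused)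
Conditions: (5aS,10bR)-2-(pentafluorophenyl)-5a,10b-dihydro-4H,6H-indeno[2,1-b][1,2,4]triazolo[4,3-d][1,4]oxazin-2-ium tetrafluoroborate (20 mol %), KN(SiMe3)2 (18 mol %), toluene (0.02 M), 23 °C
Reagents that add atoms: none
Why: The free carbene adds to the aldehyde of 17 and a proton shift gives the enaminol (an acyl-anion equivalent at C6), which adds to C5 of one dienone arm in a 6-exo-trig conjugate addition; proton transfer and loss of the carbene leave the C3/C6 1,4-diketone (intramolecular Stetter reaction, here a desymmetrization of a 4,4-disubstituted cyclohexadienone). The tether hangs from C10 and can reach C5 only on its own face, so ring B can only be cis-fused and C5 is set by geometry. C10 becomes stereogenic through the choice of arm, and the chiral carbene makes that choice. The C9 centre does not help: in the chair-like closure onto the required arm the C10 methyl is equatorial and the spectator arm axial on the forming ring, so the CH2OSi group, which must end cis to the methyl, is axial (or the ring closes through a boat). The resident centre therefore opposes the required arm by roughly one gauche interaction, a bias small enough for a catalyst that separates the arms of achiral dienones strongly. The selectivity needed is arm against arm; the minor product is a diastereomer (epimeric at both C5 and C10) and can be removed by chromatography. Slightly less base than azolium salt, so that no free base remains, and high dilution favour acyl-anion addition over enolate reactions of the aldehyde.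

Step 11
Reactants: 18 (5S,9R,10S)-11-(tert-butyldiphenylsilyloxy)-12,13,14-trinordrim-1-ene-3,6-dione
Product: 19 (5S,9R,10S)-11-(tert-butyldiphenylsilyloxy)-6,6-(ethylenedioxy)-12,13,14-trinordrim-1-en-3-one
Conditions: 1,2-bis(trimethylsilyloxy)ethane, Me3SiOTf (5 mol %), CH2Cl2, −78 → −30 °C
Reagents that add atoms: 1,2-bis(trimethylsilyloxy)ethane, C[Si](C)(C)OCCO[Si](C)(C)C
Why: Silyl triflate-catalysed ketalization at low temperature is selective for the saturated C6 ketone over the conjugated C3 enone and does not disturb C5 or the TBDPS ether. With C6 masked, C4 is the only enolisable position.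

Step 12
Reactants: 19 (5S,9R,10S)-11-(tert-butyldiphenylsilyloxy)-6,6-(ethylenedioxy)-12,13,14-trinordrim-1-en-3-one
Product: 21 (5R,9R,10S)-11-(tert-butyldiphenylsilyloxy)-6,6-(ethylenedioxy)-12-nordrim-1-en-3-one, via monomethyl ketone 20 (not isolated)
Conditions: KOtBu (3 equiv), MeI (6 equiv), THF/t-BuOH, 0 → 23 °C
Reagents that add atoms: iodomethane, CI
Why: Enolate alkylation: the enone has no γ-hydrogen (C10 is quaternary), so base can only form the cross-conjugated C3/C4 enolate, and exhaustive C-methylation gives the gem-dimethyl group. C5 is not acidic while C6 is a ketal; its descriptor changes only because the priorities change.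

Step 13
Reactants: 21 (5R,9R,10S)-11-(tert-butyldiphenylsilyloxy)-6,6-(ethylenedioxy)-12-nordrim-1-en-3-one
Product: 22 (5R,9R,10S)-11-(tert-butyldiphenylsilyloxy)-6,6-(ethylenedioxy)-12-nordriman-3-one
Conditions: H2 (1 atm), Pd/C (10% Pd on carbon), EtOAc, 23 °C
Reagents that add atoms: none
Why: Heterogeneous hydrogenation of the disubstituted enone double bond; ketone, ketal and silyl ether are inert and no stereocentre is formed.

Step 14
Reactants: 22 (5R,9R,10S)-11-(tert-butyldiphenylsilyloxy)-6,6-(ethylenedioxy)-12-nordriman-3-one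
Product: 23 (3S,5R,9R,10S)-11-(tert-butyldiphenylsilyloxy)-6,6-(ethylenedioxy)-12-nordriman-3-ol
Conditions: K[BH(sBu)3], THF, −78 °C; then H2O
Reagents that add atoms: none
Why: Hydride reduction under steric approach control: the gem-dimethyl group excludes the chair in which C4 would be axial on ring B, so C5–C6 is axial on ring A and the ketal carbon blocks the concave face of the C3 carbonyl. The bulky hydride therefore enters from the convex face (the face of the C10 methyl) and places the hydroxyl trans to the C10 methyl (3S).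

Step 15
Reactants: 23 (3S,5R,9R,10S)-11-(tert-butyldiphenylsilyloxy)-6,6-(ethylenedioxy)-12-nordriman-3-ol
Product: 24 (3S,5R,9R,10S)-3-(tert-butyldimethylsilyloxy)-11-(tert-butyldiphenylsilyloxy)-6,6-(ethylenedioxy)-12-nordrimane
Conditions: TBSOTf, 2,6-lutidine, CH2Cl2, −78 → 0 °C
Reagents that add atoms: tert-butyldimethylsilyl trifluoromethanesulfonate, CC(C)(C)[Si](C)(C)OS(=O)(=O)C(F)(F)F
Why: A silyl triflate is needed for this hindered axial carbinol. The TBS ether prevents hemiketal formation with C6 in the next step and survives the enolate chemistry that follows.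

Step 16
Reactants: 24 (3S,5R,9R,10S)-3-(tert-butyldimethylsilyloxy)-11-(tert-butyldiphenylsilyloxy)-6,6-(ethylenedioxy)-12-nordrimane
Product: 26 (3S,5S,9R,10S)-3-(tert-butyldimethylsilyloxy)-11-(tert-butyldiphenylsilyloxy)-12-nordriman-6-one (trans-fused), via cis-fused ketone 25 (not isolated)
Conditions: p-TsOH·H2O (20 mol %), acetone/H2O, 23 °C; then NaOMe (0.2 equiv), MeOH, 23 °C
Reagents that add atoms: water, O
Why: Acetal hydrolysis frees the C6 ketone, and base equilibration through the C5/C6 enolate converts the cis- into the trans-fused decalone. The cis isomer must either place the quaternary C4 axial on ring B or hold C6 and the C3 silyloxy group 1,3-diaxial on ring A, so the trans isomer should dominate strongly. Doing this before the enone exists keeps the γ-centre C9 away from base.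

Step 17
Reactants: 26 (3S,5S,9R,10S)-3-(tert-butyldimethylsilyloxy)-11-(tert-butyldiphenylsilyloxy)-12-nordriman-6-one
Product: 28 (3S,5S,9R,10S)-3-(tert-butyldimethylsilyloxy)-11-(tert-butyldiphenylsilyloxy)-12-nordrim-7-en-6-one, via silyl enol ether 27 (not isolated)
Conditions: LiN(SiMe3)2, Me3SiCl, THF, −78 °C; then Pd(OAc)2 (1.1 equiv), MeCN, 23 °C
Reagents that add atoms: none
Why: Saegusa–Ito dehydrogenation: kinetic deprotonation occurs at C7 (C5 is tertiary and shielded by C4 and C10), and palladium-mediated β-hydride elimination gives the C7=C8 enone.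

Step 18
Reactants: 28 (3S,5S,9R,10S)-3-(tert-butyldimethylsilyloxy)-11-(tert-butyldiphenylsilyloxy)-12-nordrim-7-en-6-one
Product: 30 (3S,5S,9R,10S)-3-(tert-butyldimethylsilyloxy)-11-(tert-butyldiphenylsilyloxy)drim-7-en-6-one, via silyl enol ether 29 (not isolated)
Conditions: Me2CuLi (from MeLi and CuI), Me3SiCl, THF, −78 °C; then Pd(OAc)2 (1.1 equiv), MeCN, 23 °C
Reagents that add atoms: lithium dimethylcuprate, [Li+].C[Cu-]C
Why: Conjugate addition of lithium dimethylcuprate to C8 with in situ silylation of the enolate, followed by a second Saegusa–Ito dehydrogenation, installs the C12 methyl and restores C7=C8. The transient C8 centre (methyl expected anti to the axial C10 methyl) is erased.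

Step 19
Reactants: 30 (3S,5S,9R,10S)-3-(tert-butyldimethylsilyloxy)-11-(tert-butyldiphenylsilyloxy)drim-7-en-6-one
Product: 31 (3S,5S,9R,10S)-3,11-dihydroxydrim-7-en-6-one
Conditions: HF·pyridine, pyridine/THF, 0 → 23 °C
Reagents that add atoms: none
Why: Fluoride-mediated desilylation removes both silyl ethers under buffered, weakly acidic conditions that leave the enone and its γ-centre alone.

Step 20
Reactants: 31 (3S,5S,9R,10S)-3,11-dihydroxydrim-7-en-6-one; 32 umbelliferone
Product: 33 ferocaulidin
Conditions: PPh3, diisopropyl azodicarboxylate, THF, 0 → 23 °C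
Reagents that add atoms: none
Why: Mitsunobu etherification: the acidic phenol (pKa about 8) is alkylated by the primary alcohol, while the axial secondary hydroxyl next to the gem-dimethyl group is too hindered to be activated. No stereocentre is touched, and the enone sees nothing more basic than the betaine.

## Compound list

1 | 5-[(tert-butyldimethylsilyl)oxy]pentan-1-ol | OCCCCCO[Si](C)(C)C(C)(C)C | starting material
2 | 5-[(tert-butyldimethylsilyl)oxy]pentanal | O=CCCCCO[Si](C)(C)C(C)(C)C | intermediate
3 | 1-nitropropan-2-ol (racemic) | CC(O)C[N+](=O)[O-] | starting material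
4 | 1-nitropropan-2-yl methanesulfonate | CC(OS(C)(=O)=O)C[N+](=O)[O-] | intermediate
5 | (E)-1-nitroprop-1-ene | C/C=C/[N+](=O)[O-] | intermediate
6 | (2R,3R)-2-{3-[(tert-butyldimethylsilyl)oxy]propyl}-3-methyl-4-nitrobutanal | O=C[C@H](CCCO[Si](C)(C)C(C)(C)C)[C@@H](C)C[N+](=O)[O-] | intermediate
7 | (2R,3R)-2-{3-[(tert-butyldimethylsilyl)oxy]propyl}-3-methyl-4-nitrobutan-1-ol | OC[C@H](CCCO[Si](C)(C)C(C)(C)C)[C@@H](C)C[N+](=O)[O-] | intermediate
8 | tert-butyl{[(2R,3R)-2-{3-[(tert-butyldimethylsilyl)oxy]propyl}-3-methyl-4-nitrobutyl]oxy}diphenylsilane | CC(C)(C)[Si](c1ccccc1)(c2ccccc2)OC[C@H](CCCO[Si](C)(C)C(C)(C)C)[C@@H](C)C[N+](=O)[O-] | intermediate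
9 | sodium nitronate (aci-nitro sodium salt) of 8 | CC(C)(C)[Si](c1ccccc1)(c2ccccc2)OC[C@H](CCCO[Si](C)(C)C(C)(C)C)[C@@H](C)C=[N+]([O-])[O-].[Na+] | intermediate
10 | (3R)-6-[(tert-butyldimethylsilyl)oxy]-3-{[(tert-butyldiphenylsilyl)oxy]methyl}-2-methylhexanal (C2 epimers) | O=CC(C)[C@H](CO[Si](c1ccccc1)(c2ccccc2)C(C)(C)C)CCCO[Si](C)(C)C(C)(C)C | intermediate
11 | methyl vinyl ketone (but-3-en-2-one) | CC(=O)C=C | starting material
12 | (3R)-6-[(tert-butyldimethylsilyl)oxy]-3-{[(tert-butyldiphenylsilyl)oxy]methyl}-2-methyl-2-(3-oxobutyl)hexanal (C2 epimers) | O=CC(C)(CCC(C)=O)[C@H](CO[Si](c1ccccc1)(c2ccccc2)C(C)(C)C)CCCO[Si](C)(C)C(C)(C)C | intermediate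
13 | 4-{(2R)-5-[(tert-butyldimethylsilyl)oxy]-1-[(tert-butyldiphenylsilyl)oxy]pentan-2-yl}-4-methylcyclohex-2-en-1-one (C4 epimers) | O=C1C=CC(C)(CC1)[C@H](CO[Si](c2ccccc2)(c3ccccc3)C(C)(C)C)CCCO[Si](C)(C)C(C)(C)C | intermediate
14 | [(4-{(2R)-5-[(tert-butyldimethylsilyl)oxy]-1-[(tert-butyldiphenylsilyl)oxy]pentan-2-yl}-4-methylcyclohexa-1,5-dien-1-yl)oxy]trimethylsilane (C4 epimers) | C[Si](C)(C)OC1=CCC(C)(C=C1)[C@H](CO[Si](c2ccccc2)(c3ccccc3)C(C)(C)C)CCCO[Si](C)(C)C(C)(C)C | intermediate
15 | 4-{(2R)-5-[(tert-butyldimethylsilyl)oxy]-1-[(tert-butyldiphenylsilyl)oxy]pentan-2-yl}-4-methylcyclohexa-2,5-dien-1-one | O=C1C=CC(C)(C=C1)[C@H](CO[Si](c2ccccc2)(c3ccccc3)C(C)(C)C)CCCO[Si](C)(C)C(C)(C)C | intermediate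
16 | 4-{(2R)-1-[(tert-butyldiphenylsilyl)oxy]-5-hydroxypentan-2-yl}-4-methylcyclohexa-2,5-dien-1-one | O=C1C=CC(C)(C=C1)[C@H](CO[Si](c2ccccc2)(c3ccccc3)C(C)(C)C)CCCO | intermediate
17 | (4R)-5-[(tert-butyldiphenylsilyl)oxy]-4-(1-methyl-4-oxocyclohexa-2,5-dien-1-yl)pentanal | O=CCC[C@@H](CO[Si](c1ccccc1)(c2ccccc2)C(C)(C)C)C3(C)C=CC(=O)C=C3 | intermediate
18 | (5S,9R,10S)-11-(tert-butyldiphenylsilyloxy)-12,13,14-trinordrim-1-ene-3,6-dione; cis-fused, H-5 and C11 both cis to the C10 methyl | C1CC(=O)[C@H]2CC(=O)C=C[C@@]2(C)[C@@H]1CO[Si](c3ccccc3)(c4ccccc4)C(C)(C)C | intermediate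
19 | (5S,9R,10S)-11-(tert-butyldiphenylsilyloxy)-6,6-(ethylenedioxy)-12,13,14-trinordrim-1-en-3-one | C1CC5(OCCO5)[C@H]2CC(=O)C=C[C@@]2(C)[C@@H]1CO[Si](c3ccccc3)(c4ccccc4)C(C)(C)C | intermediate
20 | 4-methyl derivative of 19 (C4 epimers) | C1CC5(OCCO5)[C@H]2C(C)C(=O)C=C[C@@]2(C)[C@@H]1CO[Si](c3ccccc3)(c4ccccc4)C(C)(C)C | intermediate
21 | (5R,9R,10S)-11-(tert-butyldiphenylsilyloxy)-6,6-(ethylenedioxy)-12-nordrim-1-en-3-one | C1CC5(OCCO5)[C@H]2C(C)(C)C(=O)C=C[C@@]2(C)[C@@H]1CO[Si](c3ccccc3)(c4ccccc4)C(C)(C)C | intermediate
22 | (5R,9R,10S)-11-(tert-butyldiphenylsilyloxy)-6,6-(ethylenedioxy)-12-nordriman-3-one | C1CC5(OCCO5)[C@H]2C(C)(C)C(=O)CC[C@@]2(C)[C@@H]1CO[Si](c3ccccc3)(c4ccccc4)C(C)(C)C | intermediate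
23 | (3S,5R,9R,10S)-11-(tert-butyldiphenylsilyloxy)-6,6-(ethylenedioxy)-12-nordriman-3-ol; hydroxyl trans to the C10 methyl | C1CC5(OCCO5)[C@H]2C(C)(C)[C@@H](O)CC[C@@]2(C)[C@@H]1CO[Si](c3ccccc3)(c4ccccc4)C(C)(C)C | intermediate
24 | (3S,5R,9R,10S)-3-(tert-butyldimethylsilyloxy)-11-(tert-butyldiphenylsilyloxy)-6,6-(ethylenedioxy)-12-nordrimane | C1CC5(OCCO5)[C@H]2C(C)(C)[C@@H](O[Si](C)(C)C(C)(C)C)CC[C@@]2(C)[C@@H]1CO[Si](c3ccccc3)(c4ccccc4)C(C)(C)C | intermediate
25 | (3S,5R,9R,10S)-3-(tert-butyldimethylsilyloxy)-11-(tert-butyldiphenylsilyloxy)-12-nordriman-6-one (cis-fused) | C1CC(=O)[C@H]2C(C)(C)[C@@H](O[Si](C)(C)C(C)(C)C)CC[C@@]2(C)[C@@H]1CO[Si](c3ccccc3)(c4ccccc4)C(C)(C)C | intermediate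
26 | (3S,5S,9R,10S)-3-(tert-butyldimethylsilyloxy)-11-(tert-butyldiphenylsilyloxy)-12-nordriman-6-one (trans-fused) | C1CC(=O)[C@@H]2C(C)(C)[C@@H](O[Si](C)(C)C(C)(C)C)CC[C@@]2(C)[C@@H]1CO[Si](c3ccccc3)(c4ccccc4)C(C)(C)C | intermediate
27 | (3S,5S,9R,10S)-3-(tert-butyldimethylsilyloxy)-11-(tert-butyldiphenylsilyloxy)-6-(trimethylsilyloxy)-12-nordrim-6-ene | C1C=C(O[Si](C)(C)C)[C@@H]2C(C)(C)[C@@H](O[Si](C)(C)C(C)(C)C)CC[C@@]2(C)[C@@H]1CO[Si](c3ccccc3)(c4ccccc4)C(C)(C)C | intermediate
28 | (3S,5S,9R,10S)-3-(tert-butyldimethylsilyloxy)-11-(tert-butyldiphenylsilyloxy)-12-nordrim-7-en-6-one | C1=CC(=O)[C@@H]2C(C)(C)[C@@H](O[Si](C)(C)C(C)(C)C)CC[C@@]2(C)[C@@H]1CO[Si](c3ccccc3)(c4ccccc4)C(C)(C)C | intermediate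
29 | (3S,5S,8R,9R,10S)-3-(tert-butyldimethylsilyloxy)-11-(tert-butyldiphenylsilyloxy)-6-(trimethylsilyloxy)drim-6-ene (C8 as expected; erased in the same step) | C[C@H]1C=C(O[Si](C)(C)C)[C@@H]2C(C)(C)[C@@H](O[Si](C)(C)C(C)(C)C)CC[C@@]2(C)[C@@H]1CO[Si](c3ccccc3)(c4ccccc4)C(C)(C)C | intermediate
30 | (3S,5S,9R,10S)-3-(tert-butyldimethylsilyloxy)-11-(tert-butyldiphenylsilyloxy)drim-7-en-6-one | CC1=CC(=O)[C@@H]2C(C)(C)[C@@H](O[Si](C)(C)C(C)(C)C)CC[C@@]2(C)[C@@H]1CO[Si](c3ccccc3)(c4ccccc4)C(C)(C)C | intermediate
31 | (3S,5S,9R,10S)-3,11-dihydroxydrim-7-en-6-one | CC1=CC(=O)[C@@H]2C(C)(C)[C@@H](O)CC[C@@]2(C)[C@@H]1CO | intermediate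
32 | umbelliferone (7-hydroxy-2H-chromen-2-one) | O=c1ccc2ccc(O)cc2o1 | starting material
33 | ferocaulidin, 7-{[(3S,5S,9R,10S)-3-hydroxy-6-oxodrim-7-en-11-yl]oxy}-2H-chromen-2-one | CC1=CC(=O)[C@@H]2C(C)(C)[C@@H](O)CC[C@@]2(C)[C@@H]1COc1ccc2ccc(=O)oc2c1 | target

## Step count and least certain steps

Total step count: 20. Longest linear sequence: 19 steps (steps 1 and 3–20, from 1 to 33); step 2 is a one-step side branch.

**Step 10 (key step).**
- What may go wrong: incomplete arm selection, because the C9 centre prefers the equatorial position in the chair-like closure and thereby works against the arm the carbene must choose. Second, closure of a six-membered carbocycle is slower than the five-membered cases, which gives aldol-type self-condensation or base-induced 5-exo Michael addition of the aldehyde enolate time to compete.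
- Fallback: take the arm choice out of the ring closure. It sets out from 13 and comes back at 18.
  - The C4 epimers of 13 are separated by chromatography. The epimer (4R)-4-{(2R)-5-[(tert-butyldimethylsilyl)oxy]-1-[(tert-butyldiphenylsilyl)oxy]pentan-2-yl}-4-methylcyclohex-2-en-1-one F1, whose only enone arm is the one that must become C4=C5, is kept; the other epimer is not lost, since step 7 converts it into 15.
  - Kinetic α'-sulfenylation (LDA, PhSSPh, THF, −78 °C) gives the 6-(phenylsulfanyl) enone F2.
  - Methanolysis with pyridinium p-toluenesulfonate gives the primary alcohol F3, and Dess–Martin oxidation gives the aldehyde F4.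
  - Carbene closure with an achiral triazolium salt onto the single enone arm gives the 2-(phenylsulfanyl)-12,13,14-trinordrimane-3,6-dione F5. Cis fusion is again enforced by the tether and no arm remains to be chosen.
  - Oxidation with mCPBA at −78 °C gives the sulfoxide F6, which on warming in toluene loses benzenesulfenic acid by syn-elimination and restores C1=C2, giving 18.

**Step 5 (Nef reaction).**
- What may go wrong: incomplete cleavage or over-oxidation of the nitronate, and partial loss of a silyl ether in basic methanol, since ozonolysis of nitronates to aldehydes is less forgiving than to ketones.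
- Fallback: change the oxidation level reached. It sets out from 8 and comes back at 10. Treatment of 8 with NaNO2 and AcOH in DMSO at 35 °C converts the primary nitro group into the carboxylic acid (3R)-6-[(tert-butyldimethylsilyl)oxy]-3-{[(tert-butyldiphenylsilyl)oxy]methyl}-2-methylhexanoic acid F7. BH3·SMe2 reduces it to the primary alcohol (3R)-6-[(tert-butyldimethylsilyl)oxy]-3-{[(tert-butyldiphenylsilyl)oxy]methyl}-2-methylhexan-1-ol F8, and Dess–Martin oxidation gives 10.

**Step 6 (Robinson annulation).**
- What may go wrong: stalling of the Michael addition at a hindered, α-branched aldehyde carbon next to a tertiary centre, so that self-condensation of 10 and polymerization of 11 take over.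
- Fallback: form the quaternary carbon by alkylation instead of conjugate addition. It sets out from 10 and comes back at 12.
  - Condensation of 10 with cyclohexylamine gives the N-cyclohexyl imine F9.
  - Deprotonation with LDA and alkylation of the aza-enolate with 2-(2-iodoethyl)-2-methyl-1,3-dioxolane (ICCC1(C)OCCO1) gives the alkylated imine F10.
  - Buffered aqueous AcOH frees the aldehyde ketal F11.
  - Pyridinium p-toluenesulfonate in wet acetone unmasks the methyl ketone to give 12, which is cyclized to 13 with pyrrolidine/AcOH as in step 6.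

**Step 14 (C3 reduction).**
- What may go wrong: poor facial selectivity if the cis-fused ring system populates a second conformation in which the concave face is open, giving the C3 epimer.
- Fallback: fix the ring fusion first, so that the well-understood trans-decalin controls the reduction. It sets out from 22 and comes back at 26.
  - Acid hydrolysis of 22 gives the cis-fused (5R,9R,10S)-11-(tert-butyldiphenylsilyloxy)-12-nordrimane-3,6-dione F12, which NaOMe equilibrates to the trans-fused (5S,9R,10S) dione F13.
  - K[BH(sBu)3] at −78 °C is expected to attack the C3 carbonyl (flanked by a methylene group) before the C6 carbonyl (flanked by the ring-fusion carbon and the peri methyl), from the equatorial side, giving the axial alcohol (3S,5S,9R,10S)-11-(tert-butyldiphenylsilyloxy)-3-hydroxy-12-nordriman-6-one F14.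
  - Silylation with TBSOTf/2,6-lutidine gives 26.

**Step 20 (Mitsunobu etherification).**
- What may go wrong: sluggish displacement at the β-branched C11 next to the quaternary C10, so that the alkoxyphosphonium intermediate decomposes by elimination or is intercepted by the hydrazide.
- Fallback: two-stage etherification through a halide. It sets out from 31 and comes back at 33. I2, PPh3 and imidazole convert the primary hydroxyl of 31 selectively into (3S,5S,9R,10R)-3-hydroxy-11-iododrim-7-en-6-one F15. Displacement with the preformed potassium salt of 32 in DMF at 60 °C gives 33; the salt is too weakly basic to disturb C9.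

## Further compounds

F1 | step 10 | (4R)-4-{(2R)-5-[(tert-butyldimethylsilyl)oxy]-1-[(tert-butyldiphenylsilyl)oxy]pentan-2-yl}-4-methylcyclohex-2-en-1-one | O=C1C=C[C@@](C)(CC1)[C@H](CO[Si](c2ccccc2)(c3ccccc3)C(C)(C)C)CCCO[Si](C)(C)C(C)(C)C
F2 | step 10 | 6-(phenylsulfanyl) derivative of F1 (C6 epimers) | O=C1C=C[C@@](C)(CC1Sc2ccccc2)[C@H](CO[Si](c3ccccc3)(c4ccccc4)C(C)(C)C)CCCO[Si](C)(C)C(C)(C)C
F3 | step 10 | primary alcohol from F2 (TBS removed) | O=C1C=C[C@@](C)(CC1Sc2ccccc2)[C@H](CO[Si](c3ccccc3)(c4ccccc4)C(C)(C)C)CCCO
F4 | step 10 | (4R)-5-[(tert-butyldiphenylsilyl)oxy]-4-[(1R)-1-methyl-4-oxo-5-(phenylsulfanyl)cyclohex-2-en-1-yl]pentanal | O=C1C=C[C@@](C)(CC1Sc2ccccc2)[C@H](CO[Si](c3ccccc3)(c4ccccc4)C(C)(C)C)CCC=O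
F5 | step 10 | (5S,9R,10S)-11-(tert-butyldiphenylsilyloxy)-2-(phenylsulfanyl)-12,13,14-trinordrimane-3,6-dione (cis-fused, C2 epimers) | C1CC(=O)[C@H]2CC(=O)C(Sc5ccccc5)C[C@@]2(C)[C@@H]1CO[Si](c3ccccc3)(c4ccccc4)C(C)(C)C
F6 | step 10 | sulfoxide of F5 | C1CC(=O)[C@H]2CC(=O)C(S(=O)c5ccccc5)C[C@@]2(C)[C@@H]1CO[Si](c3ccccc3)(c4ccccc4)C(C)(C)C
F7 | step 5 | (3R)-6-[(tert-butyldimethylsilyl)oxy]-3-{[(tert-butyldiphenylsilyl)oxy]methyl}-2-methylhexanoic acid (C2 epimers) | OC(=O)C(C)[C@H](CO[Si](c1ccccc1)(c2ccccc2)C(C)(C)C)CCCO[Si](C)(C)C(C)(C)C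
F8 | step 5 | (3R)-6-[(tert-butyldimethylsilyl)oxy]-3-{[(tert-butyldiphenylsilyl)oxy]methyl}-2-methylhexan-1-ol (C2 epimers) | OCC(C)[C@H](CO[Si](c1ccccc1)(c2ccccc2)C(C)(C)C)CCCO[Si](C)(C)C(C)(C)C
F9 | step 6 | N-cyclohexyl imine of 10 | C1CCCCC1N=CC(C)[C@H](CO[Si](c2ccccc2)(c3ccccc3)C(C)(C)C)CCCO[Si](C)(C)C(C)(C)C
F10 | step 6 | N-cyclohexyl imine of F11 (alkylated imine) | C1CCCCC1N=CC(C)(CCC4(C)OCCO4)[C@H](CO[Si](c2ccccc2)(c3ccccc3)C(C)(C)C)CCCO[Si](C)(C)C(C)(C)C
F11 | step 6 | (3R)-6-[(tert-butyldimethylsilyl)oxy]-3-{[(tert-butyldiphenylsilyl)oxy]methyl}-2-methyl-2-[2-(2-methyl-1,3-dioxolan-2-yl)ethyl]hexanal (C2 epimers) | O=CC(C)(CCC4(C)OCCO4)[C@H](CO[Si](c2ccccc2)(c3ccccc3)C(C)(C)C)CCCO[Si](C)(C)C(C)(C)C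
F12 | step 14 | (5R,9R,10S)-11-(tert-butyldiphenylsilyloxy)-12-nordrimane-3,6-dione (cis-fused) | C1CC(=O)[C@H]2C(C)(C)C(=O)CC[C@@]2(C)[C@@H]1CO[Si](c3ccccc3)(c4ccccc4)C(C)(C)C
F13 | step 14 | (5S,9R,10S)-11-(tert-butyldiphenylsilyloxy)-12-nordrimane-3,6-dione (trans-fused) | C1CC(=O)[C@@H]2C(C)(C)C(=O)CC[C@@]2(C)[C@@H]1CO[Si](c3ccccc3)(c4ccccc4)C(C)(C)C
F14 | step 14 | (3S,5S,9R,10S)-11-(tert-butyldiphenylsilyloxy)-3-hydroxy-12-nordriman-6-one | C1CC(=O)[C@@H]2C(C)(C)[C@@H](O)CC[C@@]2(C)[C@@H]1CO[Si](c3ccccc3)(c4ccccc4)C(C)(C)C
F15 | step 20 | (3S,5S,9R,10R)-3-hydroxy-11-iododrim-7-en-6-one | CC1=CC(=O)[C@@H]2C(C)(C)[C@@H](O)CC[C@@]2(C)[C@@H]1CI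
A1 | alternative 1 | δ-lactone, 6-[5-(tert-butyldimethylsilyloxy)-2,6,6-trimethylcyclohex-1-en-1-yl]-4-methyloxan-2-one (C11 acyl carbon, ring oxygen on C6, ring A with C5=C10) | CC1=C(C(C)(C)[C@@H](O[Si](C)(C)C(C)(C)C)CC1)[C@H]2C[C@H](C)CC(=O)O2
A2 | alternative 1 | Δ5-octalin C11 acid with quaternary C10 (product of the rearrangement) | C[C@H]1CC=C2C(C)(C)[C@@H](O[Si](C)(C)C(C)(C)C)CC[C@@]2(C)[C@H]1C(=O)O
A3 | alternative 2 | 2-silyloxydiene on ring A (C7=C6(OSi)–C5=C10) | C=C(O[Si](C)(C)C(C)(C)C)C1=C(C)CC[C@H](O[Si](C)(C)C(C)(C)C)C1(C)C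
A4 | alternative 2 | methyl but-2-ynoate | CC#CC(=O)OC
A5 | alternative 2 | ring B 1,4-cyclohexadiene with C6 silyl enol ether and C8=C9 enoate (cycloadduct) | CC=1CC(O[Si](C)(C)C(C)(C)C)=C2C(C)(C)[C@@H](O[Si](C)(C)C(C)(C)C)CC[C@@]2(C)C=1C(=O)OC
A6 | alternative 3 | 2,4-dimethyl-3-{[(4-methoxybenzyl)oxy]methyl}cyclohexan-1-one (ring B ketone; C2 epimerizable) | C[C@H]1CCC(=O)C(C)[C@@H]1COCc1ccc(OC)cc1
A7 | alternative 3 | 8,10-dimethyl-9-(PMB-oxymethyl) Δ4-octal-3-one (annulation product) | C[C@H]1CCC2=CC(=O)CC[C@@]2(C)[C@@H]1COCc1ccc(OC)cc1
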